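The C1/C2 sp3 pair and the C3=C4 bond of the 1,2-dihydronaphthalene ring are read as a dearomatized naphthalene-2,3-dicarboxylic acid, and the 6-carboxy-2-pyranone as a ring-cleaved 3,4,5-trihydroxyphenyl group whose ipso carbon is pyranone C4. The route rests on the bond between C1 and that carbon. In one operation a MOM-protected pyrogallyl-lithium adds to C1 of a flat, twofold-symmetric 2,3-bis[(R)-4-tert-butyloxazolinyl]-6,7-dimethoxynaphthalene (C1 and C4 homotopic): the ring is dearomatized, C1 is set by the auxiliary and C2 by protonation and equilibration to trans. Auxiliary hydrolysis, peracid intradiol cleavage with lactonization of the pyrogallol, and demethylation finish the synthesis.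

Key step: step 4

Assumption: 5-bromobenzene-1,2,3-triol (6) is taken as a catalogue compound, and the facial sense of step 4 is assigned by the usual model for 4-substituted aryloxazolines (aryl transfer from N-bound lithium on the face anti to the 4-substituent).

Step 1
Reactants: 1 4,5-dimethoxyphthalaldehyde; 2 succinonitrile
Product: 3 6,7-dimethoxynaphthalene-2,3-dicarbonitrile
Conditions: NaOEt (0.3 equiv), EtOH, 0 °C → reflux
Reagents that add atoms: none
Why: A twofold Knoevenagel-type condensation of the two CH2 groups of succinonitrile with the two formyl groups closes the new ring, and loss of two molecules of water is driven by aromatization to the naphthalene.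

Step 2
Reactants: 3 6,7-dimethoxynaphthalene-2,3-dicarbonitrile; 4 (R)-tert-leucinol (2.5 equiv)
Product: 5 2,3-bis[(4R)-4-tert-butyl-4,5-dihydrooxazol-2-yl]-6,7-dimethoxynaphthalene
Conditions: ZnCl2 (0.2 equiv), PhCl, reflux, N2 sweep
Reagents that add atoms: none
Why: The zinc-catalysed Witte–Seeliger condensation of each nitrile with the amino alcohol should give the oxazoline with loss of ammonia; the stereocentres come unchanged from (R)-tert-leucinol, and the nitrile route avoids the imide that ortho-diacid derivatives would form.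

Step 3
Reactants: 6 5-bromobenzene-1,2,3-triol
Product: 7 5-bromo-1,2,3-tris(methoxymethoxy)benzene
Conditions: NaH (3.6 equiv), MOMCl (3.6 equiv), DMF, 0 °C → rt
Reagents that add atoms: chloromethyl methyl ether, COCCl
Why: Williamson etherification of the three phenoxides gives MOM acetals that tolerate aryllithium and hydroxide and are removed by mild acid.

Step 4
Reactants: 5 2,3-bis[(4R)-4-tert-butyl-4,5-dihydrooxazol-2-yl]-6,7-dimethoxynaphthalene; 7 5-bromo-1,2,3-tris(methoxymethoxy)benzene (2.5 equiv)
Product: 11 2,2'-{(1R,2S)-6,7-dimethoxy-1-[3,4,5-tris(methoxymethoxy)phenyl]-1,2-dihydronaphthalene-2,3-diyl}bis[(4R)-4-tert-butyl-4,5-dihydrooxazole] (1,2-trans), via aryllithium 8 (not isolated), via lithium azaenolate 9 (not isolated), via cis epimer 10 (not isolated)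
Conditions: 7, t-BuLi (5.0 equiv), THF, −78 °C; add 5, −78 → −30 °C; MeOH, −78 °C; then NaOMe (0.3 equiv), MeOH–THF, rt, Ar
Reagents that add atoms: none
Why: Bromine–lithium exchange gives 8, which binds to the oxazoline nitrogen lying syn to C1 and transfers its aryl group to C1 through a six-membered N–Li···C array; this oxazoline-directed dearomatizing conjugate addition breaks the aromaticity of the substituted ring and leaves azaenolate 9 at C2, while C3=C4 stays conjugated to the second oxazoline and the dimethoxybenzene ring. The closest known reaction type is the addition of aryllithiums to chiral 3-substituted 2-naphthyloxazolines used for 1-aryl-1,2-dihydronaphthalene lignans. No ring is closed. C1 is controlled by the (R)-4-tert-butyl group, the aryl group being delivered to the face of the coplanar naphthalene–oxazoline unit opposite to tert-butyl, which should give (1R); C2 is first protonated anti to the new aryl group (cis epimer 10) and is then equilibrated by catalytic methoxide through its azaenolate to the (1R,2S)-trans arrangement, in which both substituents sit pseudoaxial. The step needs 1,4-addition rather than attack on C=N, attack at C1 rather than C4, and monoaddition: N-directed delivery secures the first, the twofold axis of 5 makes C1 and C4 homotopic, and the anionic azaenolate 9 resists a second aryllithium.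

Step 5
Reactants: 11 trans bis(oxazoline) adduct
Product: 14 (1R,2S)-6,7-dimethoxy-1-(3,4,5-trihydroxyphenyl)-1,2-dihydronaphthalene-2,3-dicarboxylic acid, via bis(oxazolinium) triflate 12 (not isolated), via MOM-protected diacid 13 (not isolated)
Conditions: MeOTf (2.4 equiv), CH2Cl2, rt; 2 M NaOH, THF–H2O, 40 °C (degassed); 6 M HCl to pH 0, i-PrOH, 50 °C (degassed)
Reagents that add atoms: sodium hydroxide, [Na+].[OH-] (both oxygens of each CO2H); methyl trifluoromethanesulfonate, COS(=O)(=O)C(F)(F)F (its methyl groups are carried only by 12 and leave with the auxiliary)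
Why: N-Methylation turns each oxazoline into an oxazolinium ion that hydroxide opens and saponifies (oxazoline removal by quaternization and alkaline hydrolysis), the epimerizable C2 stays in its thermodynamic trans arrangement, and acid then cleaves the three MOM acetals by transacetalization to i-PrOH without esterifying the acids.

Step 6
Reactants: 14 pyrogallol diacid
Product: 17 (1R,2S)-1-(6-carboxy-2-oxo-2H-pyran-4-yl)-6,7-dimethoxy-1,2-dihydronaphthalene-2,3-dicarboxylic acid, via hydroxy-o-quinone 15 (not isolated), via muconic anhydride 16 (not isolated)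
Conditions: AcOOH (2.2 equiv), AcOH, 10 °C → rt, then 50 °C
Reagents that add atoms: peracetic acid, CC(=O)OO
Why: Peracid should oxidize the electron-rich pyrogallol to hydroxy-o-quinone 15, a Baeyer–Villiger-type oxygen insertion between the two carbonyls (intradiol cleavage, as in the peracid oxidation of catechols to muconic acids) gives anhydride 16, and the enol OH acylates itself on the distal anhydride carbonyl to close the 2-pyranone and free the 6-carboxylic acid; the local symmetry of the pyrogallol makes both cleavage sites equivalent, and the methylated catechol ring and the electron-poor C3=C4 bond should react far more slowly.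

Step 7
Reactants: 17 pyranone triacid dimethyl ether
Product: 18 (1R,2S)-1-(6-carboxy-2-oxo-2H-pyran-4-yl)-6,7-dihydroxy-1,2-dihydronaphthalene-2,3-dicarboxylic acid (CNP0195322.1)
Conditions: BBr3 (8 equiv), CH2Cl2, −78 °C → rt; H2O
Reagents that add atoms: none
Why: BBr3 cleaves both aryl methyl ethers by bromide attack on the O-methyl group of the borane adduct (Lewis-acid ether cleavage) under non-basic conditions that should leave the pyranone, the C3=C4 bond and both stereocentres untouched.

Compound list
1 | 4,5-dimethoxyphthalaldehyde | COc1cc(C=O)c(C=O)cc1OC | starting material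
2 | succinonitrile | N#CCCC#N | starting material
3 | 6,7-dimethoxynaphthalene-2,3-dicarbonitrile | N#Cc1cc2cc(OC)c(OC)cc2cc1C#N | intermediate
4 | (R)-tert-leucinol | CC(C)(C)[C@@H](N)CO | starting material
5 | 2,3-bis[(4R)-4-tert-butyl-4,5-dihydrooxazol-2-yl]-6,7-dimethoxynaphthalene | COc1cc2cc(C3=N[C@H](C(C)(C)C)CO3)c(C3=N[C@H](C(C)(C)C)CO3)cc2cc1OC | intermediate
6 | 5-bromobenzene-1,2,3-triol | Oc1cc(Br)cc(O)c1O | starting material
7 | 5-bromo-1,2,3-tris(methoxymethoxy)benzene | COCOc1cc(Br)cc(OCOC)c1OCOC | intermediate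
8 | 3,4,5-tris(methoxymethoxy)phenyllithium | [Li]c1cc(OCOC)c(OCOC)c(OCOC)c1 | intermediate (not isolated)
9 | lithium azaenolate at C2 of the (1R)-aryl adduct | C1(C3=N[C@H](C(C)(C)C)CO3)=Cc2cc(OC)c(OC)cc2[C@@H](c5cc(OCOC)c(OCOC)c(OCOC)c5)C1=C4N([Li])[C@H](C(C)(C)C)CO4 | intermediate (not isolated)
10 | (1R,2R)-cis epimer of 11 | C1(C3=N[C@H](C(C)(C)C)CO3)=Cc2cc(OC)c(OC)cc2[C@@H](c5cc(OCOC)c(OCOC)c(OCOC)c5)[C@H]1C4=N[C@H](C(C)(C)C)CO4 | intermediate (not isolated)
11 | 2,2'-{(1R,2S)-6,7-dimethoxy-1-[3,4,5-tris(methoxymethoxy)phenyl]-1,2-dihydronaphthalene-2,3-diyl}bis[(4R)-4-tert-butyl-4,5-dihydrooxazole] | C1(C3=N[C@H](C(C)(C)C)CO3)=Cc2cc(OC)c(OC)cc2[C@@H](c5cc(OCOC)c(OCOC)c(OCOC)c5)[C@@H]1C4=N[C@H](C(C)(C)C)CO4 | intermediate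
12 | bis(N-methyloxazolinium) bis(triflate) of 11 | C1(C3=[N+](C)[C@H](C(C)(C)C)CO3)=Cc2cc(OC)c(OC)cc2[C@@H](c5cc(OCOC)c(OCOC)c(OCOC)c5)[C@@H]1C4=[N+](C)[C@H](C(C)(C)C)CO4.[O-]S(=O)(=O)C(F)(F)F.[O-]S(=O)(=O)C(F)(F)F | intermediate (not isolated)
13 | (1R,2S)-6,7-dimethoxy-1-[3,4,5-tris(methoxymethoxy)phenyl]-1,2-dihydronaphthalene-2,3-dicarboxylic acid (formed as its disodium salt, protonated on acidification) | O=C(O)C1=Cc2cc(OC)c(OC)cc2[C@@H](c5cc(OCOC)c(OCOC)c(OCOC)c5)[C@@H]1C(=O)O | intermediate (not isolated)
14 | (1R,2S)-6,7-dimethoxy-1-(3,4,5-trihydroxyphenyl)-1,2-dihydronaphthalene-2,3-dicarboxylic acid | O=C(O)C1=Cc2cc(OC)c(OC)cc2[C@@H](c5cc(O)c(O)c(O)c5)[C@@H]1C(=O)O | intermediate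
15 | (1R,2S)-1-(5-hydroxy-3,4-dioxocyclohexa-1,5-dien-1-yl)-6,7-dimethoxy-1,2-dihydronaphthalene-2,3-dicarboxylic acid | O=C(O)C1=Cc2cc(OC)c(OC)cc2[C@@H](C5=CC(=O)C(=O)C(O)=C5)[C@@H]1C(=O)O | intermediate (not isolated)
16 | (1R,2S)-1-(6-hydroxy-2,7-dioxo-2,7-dihydrooxepin-4-yl)-6,7-dimethoxy-1,2-dihydronaphthalene-2,3-dicarboxylic acid | O=C(O)C1=Cc2cc(OC)c(OC)cc2[C@@H](C5=CC(=O)OC(=O)C(O)=C5)[C@@H]1C(=O)O | intermediate (not isolated)
17 | (1R,2S)-1-(6-carboxy-2-oxo-2H-pyran-4-yl)-6,7-dimethoxy-1,2-dihydronaphthalene-2,3-dicarboxylic acid | O=C(O)C1=Cc2cc(OC)c(OC)cc2[C@@H](c5cc(C(=O)O)oc(=O)c5)[C@@H]1C(=O)O | intermediate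
18 | (1R,2S)-1-(6-carboxy-2-oxo-2H-pyran-4-yl)-6,7-dihydroxy-1,2-dihydronaphthalene-2,3-dicarboxylic acid (CNP0195322.1) | O=C(O)C1=Cc2cc(O)c(O)cc2[C@@H](c2cc(C(=O)O)oc(=O)c2)[C@@H]1C(=O)O | target

Total step count: 7
Longest linear sequence: 6 steps (steps 1, 2, 4, 5, 6, 7)

Steps most likely to fail

1. Step 6 (ring cleavage of the pyrogallol). The hydroxy-o-quinone may couple with unreacted pyrogallol to benzotropolone-type dimers before the peracid reaches it. The peracid may also over-oxidize, by epoxidation of C3=C4 or degradation of the ring-opened acid. The fallback sets out from 14 and replaces the peracid by copper-mediated dioxygen cleavage in methanol (CuCl, pyridine, MeOH, O2, rt), the intradiol cleavage of catechols to muconic half-esters. It should give the monomethyl 2-hydroxymuconate F1, drawn with the ester next to the enol; the regioisomeric half-ester converges on the same pyranone. Lactonization (TFA, CH2Cl2, rt) should give the pyranone methyl ester F2, and acid hydrolysis (6 M HCl, dioxane, 80 °C) comes back to the route at 17.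

2. Step 4 (key step). The two neighbouring oxazolines may twist out of the naphthalene plane or hold the aryllithium between their nitrogens, which would slow the conjugate addition and erode facial control. Proton transfer to 8 may compete. The fallback sets out from 3 and uses a single oxazoline, with the C3 carboxyl carried as an acetal. Condensation with one equivalent of 4 (ZnCl2, PhCl, reflux) should give the mono-oxazoline nitrile F3. DIBAL-H (toluene, −78 °C, then aqueous acid) should reduce the remaining nitrile to the oxazoline aldehyde F4, and HC(OMe)3/CSA/MeOH should give the oxazoline acetal F5. Addition of 8, protonation and equilibration as in step 4 should give the trans acetal adduct F6, with C1 as the only activated position. MeOTf, then NaOH, then PPTS in aqueous acetone should release the aldehyde acid F7. Pinnick oxidation (NaClO2, NaH2PO4, 2-methyl-2-butene) then gives the MOM-protected diacid and comes back to the route at 13, before the acid stage of step 5.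

3. Step 5 (auxiliary removal). Hydroxide may open the oxazolinium ions to N-methyl hydroxy amides that resist saponification. The basic stage may also shift the C3=C4 bond or allow aromatization by air. The fallback sets out from 11 and opens the rings under acid first. TFA/H2O (THF, rt) should open both oxazolines to amino esters and remove the MOM groups, giving the bis(amino ester) triol F8 as its bis(trifluoroacetate). Ac2O/pyridine caps the nitrogens, which blocks O→N acyl shift, and the phenols, giving the bis(acetamido ester) triacetate F9. LiOH (degassed THF–H2O), then HCl, cleaves all five esters and comes back to the route at 14.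

Further compounds
F1 | step 6 | 1-methyl hydrogen 2-hydroxy-4-[(1R,2S)-2,3-dicarboxy-6,7-dimethoxy-1,2-dihydronaphthalen-1-yl]hexa-2,4-dienedioate | O=C(O)C1=Cc2cc(OC)c(OC)cc2[C@@H](/C(=C/C(=O)O)/C=C(/O)C(=O)OC)[C@@H]1C(=O)O
F2 | step 6 | (1R,2S)-6,7-dimethoxy-1-[6-(methoxycarbonyl)-2-oxo-2H-pyran-4-yl]-1,2-dihydronaphthalene-2,3-dicarboxylic acid | O=C(O)C1=Cc2cc(OC)c(OC)cc2[C@@H](c5cc(C(=O)OC)oc(=O)c5)[C@@H]1C(=O)O
F3 | step 4 | 3-[(4R)-4-tert-butyl-4,5-dihydrooxazol-2-yl]-6,7-dimethoxynaphthalene-2-carbonitrile | N#Cc1cc2cc(OC)c(OC)cc2cc1C1=N[C@H](C(C)(C)C)CO1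
F4 | step 4 | 3-[(4R)-4-tert-butyl-4,5-dihydrooxazol-2-yl]-6,7-dimethoxynaphthalene-2-carbaldehyde | O=Cc1cc2cc(OC)c(OC)cc2cc1C1=N[C@H](C(C)(C)C)CO1
F5 | step 4 | (4R)-4-tert-butyl-2-[3-(dimethoxymethyl)-6,7-dimethoxynaphthalen-2-yl]-4,5-dihydrooxazole | COC(OC)c1cc2cc(OC)c(OC)cc2cc1C1=N[C@H](C(C)(C)C)CO1
F6 | step 4 | (4R)-4-tert-butyl-2-{(1R,2S)-3-(dimethoxymethyl)-6,7-dimethoxy-1-[3,4,5-tris(methoxymethoxy)phenyl]-1,2-dihydronaphthalen-2-yl}-4,5-dihydrooxazole | C1(C(OC)OC)=Cc2cc(OC)c(OC)cc2[C@@H](c5cc(OCOC)c(OCOC)c(OCOC)c5)[C@@H]1C4=N[C@H](C(C)(C)C)CO4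
F7 | step 4 | (1R,2S)-3-formyl-6,7-dimethoxy-1-[3,4,5-tris(methoxymethoxy)phenyl]-1,2-dihydronaphthalene-2-carboxylic acid | O=CC1=Cc2cc(OC)c(OC)cc2[C@@H](c5cc(OCOC)c(OCOC)c(OCOC)c5)[C@@H]1C(=O)O
F8 | step 5 | bis[(2R)-2-amino-3,3-dimethylbutyl] (1R,2S)-6,7-dimethoxy-1-(3,4,5-trihydroxyphenyl)-1,2-dihydronaphthalene-2,3-dicarboxylate | C1(C(=O)OC[C@H](N)C(C)(C)C)=Cc2cc(OC)c(OC)cc2[C@@H](c5cc(O)c(O)c(O)c5)[C@@H]1C(=O)OC[C@H](N)C(C)(C)C
F9 | step 5 | bis[(2R)-2-acetamido-3,3-dimethylbutyl] (1R,2S)-6,7-dimethoxy-1-(3,4,5-triacetoxyphenyl)-1,2-dihydronaphthalene-2,3-dicarboxylate | C1(C(=O)OC[C@H](NC(C)=O)C(C)(C)C)=Cc2cc(OC)c(OC)cc2[C@@H](c5cc(OC(C)=O)c(OC(C)=O)c(OC(C)=O)c5)[C@@H]1C(=O)OC[C@H](NC(C)=O)C(C)(C)C
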